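## Retrosynthetic overview

1. Target 14 ⇐ trans-acetonide 13 (acid hydrolysis) ⇐ diene 12 by ring-closing metathesis across C3=C4; this is the only ring-forming step.
2. Diene 12 ⇐ fragment A (keto-acetonide 7: C7, C1, C6, C5, C4) + fragment B (3-bromopropenyl benzoate 10: C2, C3) by an indium Barbier γ-benzoyloxyallylation that forms C1–C2 and sets C1 and C2.
3. Fragment A ⇐ diacetone-L-sorbose 1: sorbose C3/C4 become C6/C5, and zinc fragmentation of the 6-iodide unmasks the C1 ketone and the C4 vinyl group.
4. Fragment B ⇐ acrolein 8 + benzoyl bromide 9.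
5. Both benzoates arrive on the fragments, so the end game is the metathesis and one deprotection.

Assumption: atom labels follow the target ring (C1 quaternary carbinol, C2 CH–OBz, C3=C4, C5/C6 diol carbons, C7 the CH2OBz carbon), and 1, 8 and 9 are taken as cheap commercial chemicals.

## Route

Step 1
Reactants: 1 2,3:4,6-di-O-isopropylidene-α-L-sorbofuranose
Product: 2 1-O-benzoyl-2,3:4,6-di-O-isopropylidene-α-L-sorbofuranose
Conditions: BzCl, pyridine, DMAP (cat.), CH2Cl2, 0 °C to rt
Reagents that add atoms: benzoyl chloride, O=C(Cl)c1ccccc1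
Why: O-acylation (nucleophilic acyl substitution) of the only free hydroxyl installs the future C7 benzoate at the outset; no stereocentre is touched.

Step 2
Reactants: 2 1-O-benzoyl-2,3:4,6-di-O-isopropylidene-α-L-sorbofuranose
Product: 3 1-O-benzoyl-2,3-O-isopropylidene-α-L-sorbofuranose
Conditions: AcOH/H2O (3:2), 40 °C, monitored by TLC
Reagents that add atoms: none
Why: Acid-catalysed acetal hydrolysis is selective because the six-membered 4,6-O-isopropylidene ring is far more labile than the dioxolane spiro-fused at the anomeric carbon (the classical route to 2,3-O-isopropylidene-L-sorbofuranose); the benzoate and all stereocentres are untouched.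

Step 3
Reactants: 3 1-O-benzoyl-2,3-O-isopropylidene-α-L-sorbofuranose
Product: 4 1-O-benzoyl-6-deoxy-6-iodo-2,3-O-isopropylidene-α-L-sorbofuranose
Conditions: I2, PPh3, imidazole, THF, 0 °C to 45 °C
Reagents that add atoms: iodine, [I][I]
Why: Garegg–Samuelsson (Appel-type) iodination activates the unhindered primary C6 hydroxyl for SN2 displacement by iodide while the secondary ring hydroxyl at C4 stays free; no stereocentre is involved.

Step 4
Reactants: 4 1-O-benzoyl-6-deoxy-6-iodo-2,3-O-isopropylidene-α-L-sorbofuranose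
Product: 6 (3S,4R)-3,4-dihydroxy-2-oxohex-5-en-1-yl benzoate, via alkylzinc iodide 5 (not isolated)
Conditions: activated Zn dust, THF/H2O (4:1), ultrasound, 40 °C; then sat. aq. NH4Cl, cold extraction
Reagents that add atoms: none
Why: Bernet–Vasella reductive fragmentation: zinc inserts into the C–I bond, β-elimination of the ring oxygen opens the furanose to the terminal alkene, and the hemiketal collapses to the ketone with loss of the 2,3-acetonide as acetone, leaving sorbose C3 and C4 (future C6 and C5) unchanged.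

Step 5
Reactants: 6 (3S,4R)-3,4-dihydroxy-2-oxohex-5-en-1-yl benzoate
Product: 7 2-[(4S,5R)-5-ethenyl-2,2-dimethyl-1,3-dioxolan-4-yl]-2-oxoethyl benzoate
Conditions: 2,2-dimethoxypropane, PPTS (cat.), acetone, rt
Reagents that add atoms: 2,2-dimethoxypropane, COC(C)(C)OC
Why: Acid-catalysed transacetalisation turns the threo-diol into the trans-dioxolane, removing the free hydroxyls that would otherwise steer the next addition by chelation; no stereocentre is affected.

Step 6
Reactants: 8 acrolein; 9 benzoyl bromide
Product: 10 3-bromoprop-1-en-1-yl benzoate (E/Z mixture)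
Conditions: ZnCl2 (2 mol%), CH2Cl2, −20 °C to rt
Reagents that add atoms: none
Why: Lewis-acid-promoted 1,4-addition of the acyl bromide to the enal (bromide to the β-carbon, acylation on oxygen) gives the γ-bromo enol ester, a masked α-benzoyloxyallyl anion; no stereocentre is formed.

Step 7
Reactants: 7 2-[(4S,5R)-5-ethenyl-2,2-dimethyl-1,3-dioxolan-4-yl]-2-oxoethyl benzoate; 10 3-bromoprop-1-en-1-yl benzoate
Product: 12 (2R,3S)-2-[(4S,5R)-5-ethenyl-2,2-dimethyl-1,3-dioxolan-4-yl]-2-hydroxypent-4-ene-1,3-diyl dibenzoate, via allylindium dibromide 11 (not isolated)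
Conditions: In powder (2 equiv), 10 (2.5 equiv), THF/H2O (4:1), rt, ultrasound; diastereomers separated on silica
Reagents that add atoms: none
Why: In this indium Barbier γ-acyloxyallylation 11 adds through its γ-carbon to the activated ketone and leaves the esters alone; Felkin–Anh attack anti to the dioxolane C–O bond (no chelation in water) should set C1 with its hydroxyl erythro to the C6 oxygen, and a chair transition state with the Z-configured reagent and the branched dioxolanyl group equatorial should place the C2 benzoate threo to the C1 hydroxyl, but the C2 selectivity is not secure (see risks).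

Step 8
Reactants: 12 (2R,3S)-2-[(4S,5R)-5-ethenyl-2,2-dimethyl-1,3-dioxolan-4-yl]-2-hydroxypent-4-ene-1,3-diyl dibenzoate
Product: 13 [(3aS,4R,5S,7aR)-5-(benzoyloxy)-4-hydroxy-2,2-dimethyl-3a,4,5,7a-tetrahydro-1,3-benzodioxol-4-yl]methyl benzoate
Conditions: second-generation Grubbs catalyst (5 mol%), CH2Cl2 (0.005 M), 40 °C
Reagents that add atoms: none
Why: Ring-closing metathesis of the 1,7-diene (two monosubstituted alkenes) closes the cyclohexene at C3=C4 with loss of ethylene; the free tertiary alcohol, the allylic benzoate and the acetonide are tolerated and no stereocentre is touched.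

Step 9
Reactants: 13 [(3aS,4R,5S,7aR)-5-(benzoyloxy)-4-hydroxy-2,2-dimethyl-3a,4,5,7a-tetrahydro-1,3-benzodioxol-4-yl]methyl benzoate
Product: 14 [(1S,2S,5R,6S)-2-(benzoyloxy)-1,5,6-trihydroxycyclohex-3-en-1-yl]methyl benzoate (target)
Conditions: AcOH/H2O (4:1), 50 °C
Reagents that add atoms: none
Why: Mild acid hydrolysis removes the strained trans-fused isopropylidene acetal while the benzoates (stable and slow to migrate at low pH) stay in place, giving the target with all four stereocentres as set.

## Compound list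

1 | 2,3:4,6-di-O-isopropylidene-α-L-sorbofuranose | OC[C@]12OC(C)(C)O[C@H]1[C@@H]3OC(C)(C)OC[C@@H]3O2 | starting material
2 | 1-O-benzoyl-2,3:4,6-di-O-isopropylidene-α-L-sorbofuranose | O=C(OC[C@]12OC(C)(C)O[C@H]1[C@@H]3OC(C)(C)OC[C@@H]3O2)c1ccccc1 | intermediate
3 | 1-O-benzoyl-2,3-O-isopropylidene-α-L-sorbofuranose | O=C(OC[C@]12OC(C)(C)O[C@H]1[C@H](O)[C@H](CO)O2)c1ccccc1 | intermediate
4 | 1-O-benzoyl-6-deoxy-6-iodo-2,3-O-isopropylidene-α-L-sorbofuranose | O=C(OC[C@]12OC(C)(C)O[C@H]1[C@H](O)[C@H](CI)O2)c1ccccc1 | intermediate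
5 | alkylzinc iodide formed from 4 at C6 | O=C(OC[C@]12OC(C)(C)O[C@H]1[C@H](O)[C@H](C[Zn]I)O2)c1ccccc1 | intermediate (not isolated)
6 | (3S,4R)-3,4-dihydroxy-2-oxohex-5-en-1-yl benzoate | O=C(OCC(=O)[C@@H](O)[C@H](O)C=C)c1ccccc1 | intermediate
7 | 2-[(4S,5R)-5-ethenyl-2,2-dimethyl-1,3-dioxolan-4-yl]-2-oxoethyl benzoate (fragment A) | O=C(OCC(=O)[C@H]1OC(C)(C)O[C@@H]1C=C)c1ccccc1 | intermediate
8 | acrolein | C=CC=O | starting material
9 | benzoyl bromide | O=C(Br)c1ccccc1 | starting material
10 | 3-bromoprop-1-en-1-yl benzoate, E/Z mixture (fragment B) | BrCC=COC(=O)c1ccccc1 | intermediate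
11 | [(Z)-3-(benzoyloxy)prop-2-en-1-yl]indium dibromide (simplest formula of the allylindium bromide) | Br[In](Br)C/C=C\OC(=O)c1ccccc1 | intermediate (not isolated)
12 | (2R,3S)-2-[(4S,5R)-5-ethenyl-2,2-dimethyl-1,3-dioxolan-4-yl]-2-hydroxypent-4-ene-1,3-diyl dibenzoate | C=C[C@H](OC(=O)c1ccccc1)[C@](O)(COC(=O)c1ccccc1)[C@H]1OC(C)(C)O[C@@H]1C=C | intermediate
13 | [(3aS,4R,5S,7aR)-5-(benzoyloxy)-4-hydroxy-2,2-dimethyl-3a,4,5,7a-tetrahydro-1,3-benzodioxol-4-yl]methyl benzoate | O=C(OC[C@@]1(O)[C@@H](OC(=O)c2ccccc2)C=C[C@H]3OC(C)(C)O[C@H]13)c1ccccc1 | intermediate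
14 | [(1S,2S,5R,6S)-2-(benzoyloxy)-1,5,6-trihydroxycyclohex-3-en-1-yl]methyl benzoate | O=C(OC[C@@]1(O)[C@@H](OC(=O)c2ccccc2)C=C[C@@H](O)[C@@H]1O)c1ccccc1 | target

## Step count and risks

Total step count: 9 (five for fragment A, one for fragment B, three after the union).
Longest linear sequence: 8 steps (1 to 14 through steps 1–5 and 7–9).

Steps most likely to fail:

Step 7 (Barbier union). Four diastereomers are possible: the Felkin–Anh preference at C1 may be modest, and indium γ-acyloxyallylations of aliphatic aldehydes are often anti-selective, which here would favour the C2 epimer.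

Step 4 (zinc fragmentation). The free α,β-dihydroxy ketone 6 is water-soluble and prone to retro-aldol cleavage and 1,3-benzoyl migration during isolation. Fallback, masking O4 before the ring is opened: from iodide 4, silylation (TESOTf, 2,6-lutidine, CH2Cl2, −78 °C) gives 1-O-benzoyl-6-deoxy-6-iodo-2,3-O-isopropylidene-4-O-(triethylsilyl)-α-L-sorbofuranose F1. The same zinc fragmentation then releases (3S,4R)-3-hydroxy-2-oxo-4-[(triethylsilyl)oxy]hex-5-en-1-yl benzoate F2, which cannot undergo retro-aldol cleavage and extracts cleanly. Treatment with CSA in MeOH, then 2,2-dimethoxypropane/acetone in the same flask, swaps the silyl ether for the acetonide and comes back to the route at 7.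

Step 8 (metathesis to the trans-fused bicycle). Ring strain from the trans-dioxolane, or ruthenium chelation by the tertiary alcohol and allylic benzoate, may stall the closure, and the later hydrolysis of 13 risks acyl migration. Fallback, reversing the order: from diene 12, hydrolyse the acetonide first (AcOH/H2O, 40 °C) to (3S,4S,5S,6R)-4-[(benzoyloxy)methyl]-4,5,6-trihydroxyocta-1,7-dien-3-yl benzoate F3, then close the unprotected triol (second-generation Hoveyda–Grubbs catalyst, CH2Cl2, 40 °C), which comes back to the route directly at target 14.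

Further compounds

F1 | step 4 | 1-O-benzoyl-6-deoxy-6-iodo-2,3-O-isopropylidene-4-O-(triethylsilyl)-α-L-sorbofuranose | O=C(OC[C@]12OC(C)(C)O[C@H]1[C@H](O[Si](CC)(CC)CC)[C@H](CI)O2)c1ccccc1
F2 | step 4 | (3S,4R)-3-hydroxy-2-oxo-4-[(triethylsilyl)oxy]hex-5-en-1-yl benzoate | O=C(OCC(=O)[C@@H](O)[C@H](O[Si](CC)(CC)CC)C=C)c1ccccc1
F3 | step 8 | (3S,4S,5S,6R)-4-[(benzoyloxy)methyl]-4,5,6-trihydroxyocta-1,7-dien-3-yl benzoate | C=C[C@H](OC(=O)c1ccccc1)[C@](O)(COC(=O)c1ccccc1)[C@@H](O)[C@H](O)C=C
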